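## Structural features

The target is a labdane, (13R)‑2β‑acetoxylabd‑8(17)‑en‑15‑oic acid. Ring A (C1–C5, C10) and ring B (C5–C10) form a trans‑decalin that carries a gem‑dimethyl group at C4, an angular methyl C20 at C10, an exocyclic methylene C17 at C8, a C11–C15 acid chain at C9 with a methyl on C13, and an acetate at C2. The SMILES reads (2R,5S,9S,10S,13R), i.e. 2β‑OAc, 5α‑H, 9α‑H, 10β‑Me.

C5, C10 and C9 are contiguous and C10 is quaternary; C2 is 1,3 to both C10 and C4; C13 is insulated from the bicycle by two CH2 groups. The C2 acetate is axial and stands syn to the axial C4 methyl and to C20, so three axial groups share the β face of ring A. This is the epimer that a chair‑like ring closure or an equilibration would not deliver. Oxygen at C2 is also off the positions that cation–olefin cyclisation (C3) or Robinson‑type annulation (C3, C7, C9) place naturally.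

The fragile groups are the 1,1‑disubstituted alkene (protic acid moves it into the ring), the acetate next to a free acid, and C9, which can only be corrected while C8 is a ketone. The real difficulty is the quaternary C10 with the trans ring fusion, set in the right sense relative to an axial oxygen at C2; C13 cannot be relayed and is bought.

The key step exploits O2, C1, C10 and C20: the C2 oxygen and C20 are cis and 1,3‑diaxial on ring A. C20 can therefore be delivered to C10 from O2 through one silicon atom (O2–Si–C20) across a C5=C10 double bond, and C5 then takes hydrogen from the opposite face.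

## Logic of the disconnections

**23 ⇒ 21.** The acetyl C–O bond at O2 is cut. This keeps the acid‑labile alkene away from any ester cleavage, because the acid is already free. The forward step must acetylate a hindered axial alcohol and must not leave the C15 mixed anhydride 22 intact.

**21 ⇒ 20.** The C8=C17 bond is cut to a ketone. The ketone lets C9 settle in the equatorial configuration and gives a handle for ring B. The demand is methylenation of a hindered ketone in the presence of a carboxylate and an alkoxide.

**20 ⇒ 19 ⇒ 18.** No skeletal bond is cut. The C8 ketone is masked as a ketal, and C20–H and O2–H are traced back to C20–Si and O2–Si of one siloxane ring. The forward steps must cleave an unactivated C–Si bond and must not touch C5 or C10.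

**18 ⇒ 17 (key).** The C10–C20 bond and the C5–H bond are cut, giving a C5=C10 alkene and a bromomethylsilyl ether on O2. Two ring stereocentres (C10 quaternary, C5 at the ring fusion) disappear in one operation, leaving the bicycle with C2 as its only fixed stereocentre. The forward step needs 6‑exo attack at C10 from the face of O2 and hydrogen transfer to C5 from the other face. In one sentence: a silicon‑tethered radical cyclisation of the O2 bromomethylsilyl ether of a Δ5(10)‑octalin‑2‑ol installs the angular methyl and the trans fusion.

**17 ⇒ 16 ⇒ 15.** The O–Si bond and the ketal C–O bonds are cut. The ketal is needed because the β,γ‑unsaturated ketone would otherwise conjugate through its acidic C9–H. Ketalisation must keep the alkene at C5=C10.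

**15 ⇒ 9 + 14.** The C9–C11 bond is cut. This joins the whole side chain, with C13 already set, to the bicycle at the only carbon that is both α to C8 and allylic. The demand is C‑alkylation of a dienolate at C9 and not at C7.

**14 ⇒ 12 ⇒ 10.** Only functional groups change. C13 is bought as a half‑ester whose two arms are already differentiated; the acid arm becomes C11–C12. Reduction must be selective for the acid over the ester.

**9 ⇒ 7 (via 8).** No carbon–carbon bond is cut. Ring B is traced back to an anisole, which hides both the C8 carbonyl and the C5=C10 alkene. The dissolving‑metal reduction must protonate C6 and C9 so that the ring‑fusion alkene stays.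

**7 ⇒ 6.** The C4–C5 bond is cut. The quaternary C4 comes from a tertiary cation and ring A closes onto the arene. Attack must occur para to the methoxy group.

**6 ⇒ 4 + 5 and 4 ⇒ 1 + 2.** The C3–C4 and C1–C10 bonds are cut. C2 is bought as a three‑carbon epoxide that is opened twice at its terminal carbons, so no bond to the stereocentre is ever made or broken.

## Other disconnections considered

**Alternative 1:** (the first that comes to mind) Cut C4–C5 and C9–C10: cationic bicyclisation of the allylsilane‑terminated triene A1 to the decalin A2. This closes both rings and gives the exocyclic alkene directly. It leaves C2 unoxidised, however. Late C–H oxidation of A2 would have to choose C2 over C3, C6 and C7 next to a reactive alkene. A C2 oxygen carried in the polyene would take the equatorial (2α) position in the chair‑like closure and need an oxidation–reduction detour. Absolute control would also rest on a chiral acid. The chosen plan instead uses the axial C2 oxygen as the control element.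

**Alternative 2:** Cut C5–C6 and C9–C10 with a temporary C2–C7 bond: a [4+2] addition of a cyclic silyl dienol ether to an alkyl vinyl ketone gives the bicyclo[2.2.2]octene A3; retro‑aldol opening and intramolecular Michael addition give the dione A4. This is the shortest plan found. It is not chosen because a nucleophile tethered to C5 attacks the enone carbon C10 axially, which favours the cis ring fusion. In addition, the cis and trans diones should be close in energy, since the trans isomer pays for the syn‑diaxial C19/C20 pair, so equilibration would not rescue the fusion. The two ketones of A4 would also need to be told apart.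

**Alternative 3:** Cut C5–C10 and C8–C9: intramolecular Diels–Alder reaction of the acyclic trienal A5 to the octalin A6. This closes both rings and sets C5, C9 and C10 through an endo transition state. It needs a β,β‑disubstituted enal as dienophile, which reacts poorly. A C2 stereocentre in the tether would again end equatorial; a ketal, as in A5, needs an external chiral catalyst instead. The work after the cycloaddition (C6=C7 reduction, unmasking of C17, chain extension, C2 inversion) makes the route clearly longer than the chosen one.

Key step: step 10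

Remark: compound 10, the (R)‑half‑ester of 3‑methylglutaric acid, is taken as a catalogue compound.

## Route

Step 1
Reactants: 1 3-methoxyphenylmagnesium bromide; 2 (S)-epichlorohydrin
Product: 4 (2S)-2-[(3-methoxyphenyl)methyl]oxirane, via chlorohydrin 3 (not isolated)
Conditions: CuI (5 mol %), THF, −40 to 0 °C; then 2 M NaOH (aq), rt
Reagents that add atoms: none
Why: Copper-catalysed Grignard opening of the epoxide at its CH2 terminus, then intramolecular Williamson closure of the chlorohydrin to the new epoxide. No bond to the stereocentre is made or broken, so C2 of the target is bought from 2.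

Step 2
Reactants: 4 (2S)-2-[(3-methoxyphenyl)methyl]oxirane; 5 isopropenylmagnesium bromide
Product: 6 (2R)-1-(3-methoxyphenyl)-4-methylpent-4-en-2-ol
Conditions: CuI (10 mol %), THF, −30 to 0 °C; aq. NH4Cl
Reagents that add atoms: none
Why: Copper-catalysed SN2 opening of the monosubstituted epoxide at the terminal carbon forms C3–C4. The stereocentre is untouched; the descriptor changes to R by priority only.

Step 3
Reactants: 6 (2R)-1-(3-methoxyphenyl)-4-methylpent-4-en-2-ol
Product: 7 (2R)-7-methoxy-4,4-dimethyl-1,2,3,4-tetrahydronaphthalen-2-ol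
Conditions: MeSO3H (3 equiv), CH2Cl2, 0 °C to rt
Reagents that add atoms: none
Why: Friedel–Crafts cyclialkylation: protonation of the 1,1-disubstituted alkene gives the tertiary C4 cation, which closes the six-membered ring on the arene carbon para to the methoxy group. This makes the quaternary C4 and the C4–C5 bond; no new stereocentre forms.

Step 4
Reactants: 7 (2R)-7-methoxy-4,4-dimethyl-1,2,3,4-tetrahydronaphthalen-2-ol
Product: 9 (7R)-7-hydroxy-5,5-dimethyl-3,4,5,6,7,8-hexahydronaphthalen-2(1H)-one, via enol ether 8 (not isolated)
Conditions: Li (8 equiv), NH3 (l), THF, t-BuOH (4 equiv), −78 to −33 °C; NH4Cl; then (CO2H)2, MeOH–H2O, rt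
Reagents that add atoms: water, O
Why: Birch reduction protonates the two unsubstituted carbons ortho and meta to the methoxy group (C9 and C6), which leaves the enol ether and the tetrasubstituted C5=C10 alkene. Oxalic acid hydrolyses the enol ether without moving the alkene into conjugation.

Step 5
Reactants: 10 (3R)-5-methoxy-3-methyl-5-oxopentanoic acid
Product: 12 (4R)-4-methyloxan-2-one, via hydroxy ester 11 (not isolated)
Conditions: BH3·SMe2 (1.1 equiv), THF, 0 °C to rt; MeOH; then p-TsOH (cat.), CH2Cl2, rt
Reagents that add atoms: none
Why: Borane reduces the free acid in the presence of the methyl ester, and the hydroxy ester lactonises under acid. The C13 stereocentre is not touched.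

Step 6
Reactants: 12 (4R)-4-methyloxan-2-one
Product: 14 methyl (3S)-5-iodo-3-methylpentanoate, via silyl ester 13 (not isolated)
Conditions: Me3SiI (1.3 equiv), CH2Cl2, 0 °C to rt; then MeOH, rt
Reagents that add atoms: iodotrimethylsilane, C[Si](C)(C)I; methanol, CO
Why: Iodide opens the silyl-activated lactone by SN2 attack at the O–CH2 carbon (C11). Methanol, with the HI formed in situ as catalyst, turns the silyl ester into the methyl ester.

Step 7
Reactants: 9 (7R)-7-hydroxy-5,5-dimethyl-3,4,5,6,7,8-hexahydronaphthalen-2(1H)-one; 14 methyl (3S)-5-iodo-3-methylpentanoate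
Product: 15 methyl (3R)-5-[(7R)-7-hydroxy-5,5-dimethyl-2-oxo-1,2,3,4,5,6,7,8-octahydronaphthalen-1-yl]-3-methylpentanoate (both epimers at C9 of the labdane numbering)
Conditions: LiN(i-Pr)2 (2.2 equiv), THF, −78 °C; DMPU; 14 (1.2 equiv), −78 to −20 °C
Reagents that add atoms: none
Why: Alkylation of the linear lithium dienolate of a β,γ-unsaturated ketone: the doubly activated C9 proton (α to the carbonyl and allylic) is removed and carbon electrophiles react at that α carbon. This forms C9–C11 and keeps the C5=C10 alkene; the first equivalent of base goes to the hydroxyl. C9 forms as a mixture and is corrected in step 12.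

Step 8
Reactants: 15 methyl (3R)-5-[(7R)-7-hydroxy-5,5-dimethyl-2-oxo-1,2,3,4,5,6,7,8-octahydronaphthalen-1-yl]-3-methylpentanoate
Product: 16 methyl (13R)-8,8-ethylenedioxy-2β-hydroxy-17,20-dinorlabd-5(10)-en-15-oate (both C9 epimers)
Conditions: HOCH2CH2OH, p-TsOH (cat.), benzene, reflux, azeotropic removal of water
Reagents that add atoms: ethylene glycol, OCCO
Why: Acid-catalysed ketalisation; a β,γ-unsaturated ketone ketalises with the alkene in the tetrasubstituted β,γ position, and any conjugated enone formed from 15 should converge on the same ketal. The ketal protects C8 and removes the acidic C9 proton.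

Step 9
Reactants: 16 methyl (13R)-8,8-ethylenedioxy-2β-hydroxy-17,20-dinorlabd-5(10)-en-15-oate
Product: 17 methyl (13R)-2β-{[(bromomethyl)dimethylsilyl]oxy}-8,8-ethylenedioxy-17,20-dinorlabd-5(10)-en-15-oate
Conditions: BrCH2SiMe2Cl (1.3 equiv), Et3N, DMAP (cat.), CH2Cl2, 0 °C
Reagents that add atoms: (bromomethyl)chlorodimethylsilane, C[Si](C)(Cl)CBr
Why: Silylation of the secondary alcohol with the chlorosilane (amine base, DMAP catalysis) puts the radical precursor on O2.

Step 10
Reactants: 17 methyl (13R)-2β-{[(bromomethyl)dimethylsilyl]oxy}-8,8-ethylenedioxy-17,20-dinorlabd-5(10)-en-15-oate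
Product: 18 methyl (13R)-8,8-ethylenedioxy-17-norlabdan-15-oate with O-2β and C-20 joined through SiMe2 (six-membered C2–O–Si–C20–C10–C1 siloxane; 5α-H, 10β; both C9 epimers)
Conditions: Bu3SnH (1.3 equiv, syringe pump), AIBN (cat.), benzene (0.005 M), 80 °C
Reagents that add atoms: none
Why: The tin radical abstracts bromine from 17 to give a primary α-silyl radical; with the C2–O bond pseudo-axial this radical reaches C10, the near carbon of the tetrasubstituted C5=C10 alkene, and adds through a six-membered chair-like transition state to give the tertiary C5 radical, which takes a hydrogen atom from Bu3SnH. The closest known reaction type is the silicon-tethered radical cyclisation of (bromomethyl)dimethylsilyl ethers of allylic and homoallylic alcohols (temporary silicon connection), which is used to place methyl and hydroxymethyl groups cis to a hydroxyl, including on ring-fusion alkenes. One ring is closed, the temporary 1-oxa-2-silacyclohexane C2–O–Si–C20–C10–C1, in the 6-exo-trig mode. C10 is controlled by the tether: the O–Si–CH2 chain can only reach the face of C10 on which O2 stands, so C20 ends cis to O2 (β, axial) and C10 becomes quaternary with the configuration of the target. C5 is controlled in the hydrogen transfer: the β face of the planar C5 radical is covered by the new axial C10–C20 bond with its siloxane bridge and by the axial C4 methyl, so hydrogen should arrive from the α face and the ring fusion should become trans. The step needs cyclisation at C10 to beat both reduction of the primary radical and seven-membered closure at C5; the 6-exo mode and the position of C5 next to the quaternary C4 secure the regiochemistry, and slow addition of the stannane at high dilution gives the slow addition to a tetrasubstituted alkene time to occur. Both C9 epimers are carried through, since C9 is corrected in step 12.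

Step 11
Reactants: 18 the siloxane of step 10
Product: 19 (13R)-8,8-ethylenedioxy-2β-hydroxy-17-norlabdan-15-oic acid (5α, 10β-methyl; both C9 epimers)
Conditions: KOt-Bu (6 equiv), DMSO, H2O (3 equiv), 60 °C; then dilute HCl to pH 3
Reagents that add atoms: water, O
Why: Base-induced protodesilylation of the cyclic siloxane (opening at silicon, then alkoxide-assisted cleavage of the C20–Si bond) turns the tether into the C20 methyl and the free 2β-hydroxyl. The hydroxide formed from the added water saponifies the methyl ester in the same operation; no stereocentre is touched.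

Step 12
Reactants: 19 (13R)-8,8-ethylenedioxy-2β-hydroxy-17-norlabdan-15-oic acid
Product: 20 (13R)-2β-hydroxy-8-oxo-17-norlabdan-15-oic acid
Conditions: 3 M HCl, THF, 40 °C
Reagents that add atoms: water, O
Why: Acidic ketal hydrolysis. Acid-catalysed enolisation of the C8 ketone toward C9 should equilibrate the side chain into the equatorial β position (9α-H), the configuration of the target.

Step 13
Reactants: 20 (13R)-2β-hydroxy-8-oxo-17-norlabdan-15-oic acid
Product: 21 (13R)-2β-hydroxylabd-8(17)-en-15-oic acid
Conditions: Ph3PCH3Br (6 equiv), KOt-Bu (5.8 equiv), toluene, 0 to 90 °C; then aq. NH4Cl, dilute HCl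
Reagents that add atoms: methyltriphenylphosphonium bromide, C[P+](c1ccccc1)(c1ccccc1)c1ccccc1.[Br-]
Why: Wittig methylenation; excess ylide tolerates the carboxylate and the alkoxide. Basic conditions can only hold C9 in the equatorial configuration already reached.

Step 14
Reactants: 21 (13R)-2β-hydroxylabd-8(17)-en-15-oic acid
Product: 23 (13R)-2β-acetoxylabd-8(17)-en-15-oic acid, via mixed anhydride 22 (not isolated)
Conditions: Ac2O (6 equiv), pyridine, DMAP (0.2 equiv), 40 °C; then THF–H2O, NaHCO3, rt; acidify to pH 3
Reagents that add atoms: acetic anhydride, CC(=O)OC(C)=O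
Why: DMAP-catalysed acetylation of the hindered axial alcohol. The mixed anhydride formed at C15 is far more labile than the secondary acetate and is hydrolysed by aqueous bicarbonate; no strong acid meets the exocyclic alkene.

## Compound list

1 | 3-methoxyphenylmagnesium bromide | COc1cccc([Mg]Br)c1 | starting material
2 | (S)-epichlorohydrin, (2S)-2-(chloromethyl)oxirane | ClC[C@@H]1CO1 | starting material
3 | (2S)-1-chloro-3-(3-methoxyphenyl)propan-2-ol | ClC[C@@H](O)Cc1cccc(OC)c1 | intermediate (not isolated)
4 | (2S)-2-[(3-methoxyphenyl)methyl]oxirane | C1[C@@H](O1)Cc1cccc(OC)c1 | intermediate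
5 | isopropenylmagnesium bromide | CC(=C)[Mg]Br | starting material
6 | (2R)-1-(3-methoxyphenyl)-4-methylpent-4-en-2-ol | C=C(C)C[C@@H](O)Cc1cccc(OC)c1 | intermediate
7 | (2R)-7-methoxy-4,4-dimethyl-1,2,3,4-tetrahydronaphthalen-2-ol | CC1(C)C[C@@H](O)Cc2cc(OC)ccc21 | intermediate
8 | (2R)-7-methoxy-4,4-dimethyl-1,2,3,4,5,8-hexahydronaphthalen-2-ol | CC1(C)C[C@@H](O)CC2=C1CC=C(OC)C2 | intermediate (not isolated)
9 | (7R)-7-hydroxy-5,5-dimethyl-3,4,5,6,7,8-hexahydronaphthalen-2(1H)-one | CC1(C)C[C@@H](O)CC2=C1CCC(=O)C2 | intermediate
10 | (3R)-5-methoxy-3-methyl-5-oxopentanoic acid (methyl hydrogen (R)-3-methylglutarate) | OC(=O)C[C@@H](C)CC(=O)OC | starting material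
11 | methyl (3R)-5-hydroxy-3-methylpentanoate | OCC[C@@H](C)CC(=O)OC | intermediate (not isolated)
12 | (4R)-4-methyloxan-2-one | O=C1OCC[C@@H](C)C1 | intermediate
13 | trimethylsilyl (3S)-5-iodo-3-methylpentanoate | ICC[C@@H](C)CC(=O)O[Si](C)(C)C | intermediate (not isolated)
14 | methyl (3S)-5-iodo-3-methylpentanoate | ICC[C@@H](C)CC(=O)OC | intermediate
15 | methyl (3R)-5-[(7R)-7-hydroxy-5,5-dimethyl-2-oxo-1,2,3,4,5,6,7,8-octahydronaphthalen-1-yl]-3-methylpentanoate, C9 epimers (C9 left undefined) | CC1(C)C[C@@H](O)CC2=C1CCC(=O)C2CC[C@@H](C)CC(=O)OC | intermediate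
16 | methyl (13R)-8,8-ethylenedioxy-2β-hydroxy-17,20-dinorlabd-5(10)-en-15-oate, C9 epimers | CC1(C)C[C@@H](O)CC2=C1CCC3(OCCO3)C2CC[C@@H](C)CC(=O)OC | intermediate
17 | methyl (13R)-2β-{[(bromomethyl)dimethylsilyl]oxy}-8,8-ethylenedioxy-17,20-dinorlabd-5(10)-en-15-oate, C9 epimers | CC1(C)C[C@@H](O[Si](C)(C)CBr)CC2=C1CCC3(OCCO3)C2CC[C@@H](C)CC(=O)OC | intermediate
18 | methyl (13R)-8,8-ethylenedioxy-17-norlabdan-15-oate with O-2β and C-20 joined through SiMe2 (5α-H, 10β), C9 epimers | C12(OCCO1)CC[C@H]3C(C)(C)C[C@H]4O[Si](C)(C)C[C@@]3(C4)C2CC[C@@H](C)CC(=O)OC | intermediate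
19 | (13R)-8,8-ethylenedioxy-2β-hydroxy-17-norlabdan-15-oic acid, C9 epimers | C12(OCCO1)CC[C@H]3C(C)(C)C[C@@H](O)C[C@]3(C)C2CC[C@@H](C)CC(=O)O | intermediate
20 | (13R)-2β-hydroxy-8-oxo-17-norlabdan-15-oic acid; (3R)-5-[(1R,4aS,7R,8aS)-7-hydroxy-5,5,8a-trimethyl-2-oxodecahydronaphthalen-1-yl]-3-methylpentanoic acid | O=C1CC[C@H]2C(C)(C)C[C@@H](O)C[C@]2(C)[C@H]1CC[C@@H](C)CC(=O)O | intermediate
21 | (13R)-2β-hydroxylabd-8(17)-en-15-oic acid; (3R)-5-[(1S,4aS,7R,8aS)-7-hydroxy-5,5,8a-trimethyl-2-methylidenedecahydronaphthalen-1-yl]-3-methylpentanoic acid | C=C1CC[C@H]2C(C)(C)C[C@@H](O)C[C@]2(C)[C@H]1CC[C@@H](C)CC(=O)O | intermediate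
22 | acetic (13R)-2β-acetoxylabd-8(17)-en-15-oic anhydride | C=C1CC[C@H]2C(C)(C)C[C@@H](OC(C)=O)C[C@]2(C)[C@H]1CC[C@@H](C)CC(=O)OC(C)=O | intermediate (not isolated)
23 | (13R)-2β-acetoxylabd-8(17)-en-15-oic acid; (3R)-5-[(1S,4aS,7R,8aS)-7-acetoxy-5,5,8a-trimethyl-2-methylidenedecahydronaphthalen-1-yl]-3-methylpentanoic acid (CNP0205865.1) | C=C1CC[C@H]2C(C)(C)C[C@@H](OC(C)=O)C[C@]2(C)[C@H]1CC[C@@H](C)CC(=O)O | target

## Step count and least certain steps

Total step count: 14. Longest linear sequence: 12 (steps 1–4 and 7–14); steps 5 and 6 make the side chain.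

**Step 10 (key step).** The most likely failure is hydrogen transfer to the primary radical before it cyclises. Addition to a tetrasubstituted alkene flanked by the C4 gem‑dimethyl group and the substituted C9 is slow, so the bromide could simply be reduced. A second risk is loss of face selectivity in the hydrogen transfer to C5, which would erode the trans fusion.
Fallback (sets out from 16, returns at 19): hydroxyl‑directed Simmons–Smith cyclopropanation (Et2Zn, CH2I2, CH2Cl2, 0 °C) of the C5=C10 alkene on the face of the C2 hydroxyl should give methyl (13R)-8,8-ethylenedioxy-2β-hydroxy-5β,10β-methano-17,20-dinorlabdan-15-oate F1. Anhydrous acid (HCl, CHCl3) should open the three‑membered ring at the C5–C20 bond; the tertiary C5 cation loses a proton from C6 to give methyl (13R)-8,8-ethylenedioxy-2β-hydroxy-17-norlabd-5-en-15-oate F2. MHAT hydrogenation (Mn(dpm)3, PhSiH3, t-BuOOH, i-PrOH) should deliver hydrogen to the C5 radical from the α face and give methyl (13R)-8,8-ethylenedioxy-2β-hydroxy-17-norlabdan-15-oate F3. Saponification with LiOH returns to 19.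

**Step 7.** Proton exchange between product and dienolate could cause double alkylation, and competing deprotonation at C7 would give the regioisomer; both are aggravated by the unactivated primary iodide.
Fallback (sets out from 9, returns at 16): acid (HCl, MeOH) moves the alkene of 9 into conjugation to give (7R)-7-hydroxy-5,5-dimethyl-4,4a,5,6,7,8-hexahydronaphthalen-2(3H)-one F4. α‑Iodination (I2, pyridine, CH2Cl2) gives (7R)-7-hydroxy-1-iodo-5,5-dimethyl-4,4a,5,6,7,8-hexahydronaphthalen-2(3H)-one F5. Zinc insertion into 14 gives methyl (3S)-5-(iodozincio)-3-methylpentanoate F6, and Negishi coupling with F5 (PdCl2(dppf), THF) gives methyl (3R)-5-[(7R)-7-hydroxy-5,5-dimethyl-2-oxo-2,3,4,4a,5,6,7,8-octahydronaphthalen-1-yl]-3-methylpentanoate F7. The ketalisation of step 8, which moves the alkene to C5=C10, returns to 16.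

**Step 3.** Competing ring closure at the arene carbon ortho to the methoxy group, or acid‑induced dehydration of the secondary alcohol, would lower the yield of the single tetralin.
Fallback (sets out from 6, returns at 7): bromination para to the methoxy group (NBS, MeCN) gives (2R)-1-(2-bromo-5-methoxyphenyl)-4-methylpent-4-en-2-ol F8. Reductive Heck cyclisation (Pd(OAc)2, PPh3, HCO2Na, DMF, 80 °C; 6‑exo closure, then formate reduction of the neopentyl palladium species) fixes the ring‑closure position and gives 7.

**Step 13.** The basic ylide may enolise the hindered C8 ketone, which is flanked by the substituted C9 and shielded by C20, instead of adding to it; the ketone would then be recovered.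
Fallback (sets out from 20, returns at 21): Peterson olefination in two steps. Addition of Me3SiCH2MgCl with CeCl3 (THF, −78 to 0 °C) gives (13R)-2β,8-dihydroxy-17-(trimethylsilyl)labdan-15-oic acid F9 (C8 epimers). Elimination with HF·pyridine or KH then gives 21.

## Further compounds

F1 | step 10 | methyl (13R)-8,8-ethylenedioxy-2β-hydroxy-5β,10β-methano-17,20-dinorlabdan-15-oate (C9 epimers) | C12(OCCO1)CC[C@]3(C4)C(C)(C)C[C@@H](O)C[C@]34C2CC[C@@H](C)CC(=O)OC
F2 | step 10 | methyl (13R)-8,8-ethylenedioxy-2β-hydroxy-17-norlabd-5-en-15-oate (C9 epimers) | C12(OCCO1)CC=C3C(C)(C)C[C@@H](O)C[C@]3(C)C2CC[C@@H](C)CC(=O)OC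
F3 | step 10 | methyl (13R)-8,8-ethylenedioxy-2β-hydroxy-17-norlabdan-15-oate (C9 epimers) | C12(OCCO1)CC[C@H]3C(C)(C)C[C@@H](O)C[C@]3(C)C2CC[C@@H](C)CC(=O)OC
F4 | step 7 | (7R)-7-hydroxy-5,5-dimethyl-4,4a,5,6,7,8-hexahydronaphthalen-2(3H)-one (C4a epimers) | CC1(C)C[C@@H](O)CC2=CC(=O)CCC12
F5 | step 7 | (7R)-7-hydroxy-1-iodo-5,5-dimethyl-4,4a,5,6,7,8-hexahydronaphthalen-2(3H)-one (C4a epimers) | CC1(C)C[C@@H](O)CC2=C(I)C(=O)CCC12
F6 | step 7 | methyl (3S)-5-(iodozincio)-3-methylpentanoate | I[Zn]CC[C@@H](C)CC(=O)OC
F7 | step 7 | methyl (3R)-5-[(7R)-7-hydroxy-5,5-dimethyl-2-oxo-2,3,4,4a,5,6,7,8-octahydronaphthalen-1-yl]-3-methylpentanoate (C4a epimers) | CC1(C)C[C@@H](O)CC2=C(CC[C@@H](C)CC(=O)OC)C(=O)CCC12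
F8 | step 3 | (2R)-1-(2-bromo-5-methoxyphenyl)-4-methylpent-4-en-2-ol | C=C(C)C[C@@H](O)Cc1cc(OC)ccc1Br
F9 | step 13 | (13R)-2β,8-dihydroxy-17-(trimethylsilyl)labdan-15-oic acid (C8 epimers) | C[Si](C)(C)CC1(O)CC[C@H]2C(C)(C)C[C@@H](O)C[C@]2(C)[C@H]1CC[C@@H](C)CC(=O)O
A1 | alternative 1 | methyl (3R,6Z,10E)-3,11,15-trimethyl-7-[(trimethylsilyl)methyl]hexadeca-6,10,14-trienoate | CC(C)=CCC/C(C)=C/CC/C(C[Si](C)(C)C)=C/CC[C@@H](C)CC(=O)OC
A2 | alternative 1 | methyl (13R)-labd-8(17)-en-15-oate | C=C1CC[C@H]2C(C)(C)CCC[C@]2(C)[C@H]1CC[C@@H](C)CC(=O)OC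
A3 | alternative 2 | tert-butyl (3R)-7-[(1S,2R,4S)-1-[(tert-butyldimethylsilyl)oxy]-5,8,8-trimethylbicyclo[2.2.2]oct-5-en-2-yl]-3-methyl-7-oxoheptanoate | O([Si](C)(C)C(C)(C)C)[C@@]12C=C(C)[C@@H](C[C@H]1C(=O)CCC[C@@H](C)CC(=O)OC(C)(C)C)C(C)(C)C2
A4 | alternative 2 | tert-butyl (13R)-2,8-dioxo-17-norlabdan-15-oate | O=C1CC[C@H]2C(C)(C)CC(=O)C[C@]2(C)[C@H]1CC[C@@H](C)CC(=O)OC(C)(C)C
A5 | alternative 3 | (2E)-4-{2-[(3E,5E)-7-[(4-methoxybenzyl)oxy]-2,2-dimethylhepta-3,5-dien-1-yl]-1,3-dioxolan-2-yl}-3-methylbut-2-enal | O=C/C=C(\C)CC1(OCCO1)CC(C)(C)/C=C/C=C/COCc1ccc(OC)cc1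
A6 | alternative 3 | 2,2-ethylenedioxy-17-[(4-methoxybenzyl)oxy]-12,13,14,15,16-pentanorlabd-6-en-11-al (5α-H, 8α-H, 9α-H, 10β-methyl) | COc1ccc(cc1)COC[C@H]2C=C[C@H]3C(C)(C)CC4(OCCO4)C[C@]3(C)[C@H]2C=O
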